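At 6.0 min the reading of Q says little by itself. I set it beside free Z, and that pair is what to watch in this run.

| setting | elm | cedar | flask |
|---|---|---|---|
| D | 0.10 M | 0.40 M | 0.20 M |
| Z | 1.05 equiv | 1.05 equiv | 1.05 equiv |
| remark | run made earlier | run made earlier |  |
| time |  |  | 6.0 min |

- elm (time / min: Q / %, X / %): 0.500: 14, 6; 0.833: 21, 13; 1.50: 30, 17; 3.00: 36, 31; 6.00: 42, 37
- cedar (time / min: Q / %, X / %): 0.500: 5, 1; 1.50: 11, 2; 3.00: 18, 0; 4.00: 23, 4; 6.00: 23, 3

(readings scatter by 2 percentage points)

- percentages count the D that a species holds: one E counts as two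
- solid, in amounts per volume of the solution: D
- the numbers in the tables scatter with a standard deviation of 2 percentage points
- steps under discussion: X + Z <-> Q; D + Q -> E; D <-> X
- at the start none of D is in solution
- X means what is dissolved; the solid is not counted in it

1. Q at 6.0 min, in percent of the D charged
2. concentration of X in solution at 6.0 min, in percent of saturation

I treat X + Z ⇌ Q as a fast pre-equilibrium and follow one molecule of Z, which sits in Q, in E or free; for this reckoning I set E aside. Elm's last reading, with free Z taken as the charge less Q, gives 0.667: these are the binding odds, cQ/cZ, of that molecule. Elm's cX at that reading is 0.0370 M, so the odds per unit of cX are 18.0 M⁻¹.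

Now I turn the question round. For Q to hold half of D at these equivalents, with E still set aside, the odds must reach 0.909, and that asks for a cX of 0.0505 M, above elm's reading. With elm's cX, the flask's equivalents give me an estimate of 42.0 % for Q, and any Z held in E lowers it.

The forecast gives 46 % of Q, above my estimate, and 80 % of saturation. Its ground is: “Elm and cedar both fit a quick equilibrium X + Z ⇌ Q”.

The flask gives 35.3 % of Q, below my estimate, and 84.3 % of saturation.

    X + Z ⇌ Q (K = 19.0 M⁻¹, k = 28.0 M⁻¹ s⁻¹)
    D + Q → E (k = 0.0170 M⁻¹ s⁻¹)
    D ⇌ X, rate k3*(cs3 - [X]) while solid is left; crystals form when [X] > cs3 (solubility = 39.0 mM, k = 0.0190 s⁻¹)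

The flask's final Q and free Z give odds of 0.624, and elm's 18.0 M⁻¹ times the flask's final cX gives 0.593. In a neighbouring flask with 0.34 M of D, the same two reckonings give 0.448 and 0.426, with Q at 26.6 %. Q stays low in the flask chiefly because Q falls back to X + Z: the run without that return ends at 78.6 % of Q instead of 35.3 %.

The earlier runs and the new flask are simulated with constants of no real substance.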